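**Plan**

- Retrosynthesis: the C5 hydroxyl is written as its methyl ether and the C2' methoxy as a free phenol. Ring B is then cut at C5'–C6', C1'–C2' and C2'–C3' into 2-ethynylchromone 10, carbene complex 15 and one of its carbonyl ligands.
- Enabling feature: ring B has oxygens on C2' and C5' para to each other and a methoxy on C4' next to C5'. This is the 4-methoxyphenol that a methoxy(1-methoxyvinyl)carbene (C5', C4', C3'), a carbonyl ligand (C2') and a terminal alkyne (C1', C6') assemble.
- Alkyne 10 goes back to aldehyde 9 (one-carbon homologation), to 2-methylchromone 8, and to acetophenone 6 plus ethyl acetate (C2–C3 and O1–C2). Acetophenone 6 comes from 1,2,3,4-tetramethoxybenzene by hydroxylation and acylation.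
- Forward order: ring A is bought with 1, ring C closes in step 3, ring B closes last in step 7, then two O-methyl adjustments follow.
- Stereochemistry: the target has no stereocentre and no stereogenic double bond. Only regiochemistry has to be controlled (alkyne insertion in step 7, chelation in step 9).

Key step: step 7

Remark: unprimed locants (O1, C2–C8a) belong to the chromone (ring A benzo, ring C pyranone) and primed locants to ring B; methyl vinyl ether is used as the commercial liquefied gas, condensed into cold THF.

**Route**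

Step 1
Reactants: 1 1,2,3,4-tetramethoxybenzene
Product: 4 2,3,4,5-tetramethoxyphenol, via aryllithium 2 (not isolated), via lithium aryltrimethoxyborate 3 (not isolated)
Conditions: n-BuLi, TMEDA, THF, 0 °C to rt; B(OMe)3, −78 °C to rt; then AcOH, 30% aq. H2O2, 0 °C
Reagents that add atoms: hydrogen peroxide, OO
Why: Directed ortho-metalation removes one of the two equivalent ring hydrogens next to a methoxy group, the aryllithium is trapped as the borate, and boronate oxidation (1,2-aryl shift from boron to oxygen) should give the phenol.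

Step 2
Reactants: 4 2,3,4,5-tetramethoxyphenol
Product: 6 2-hydroxy-3,4,5,6-tetramethoxyacetophenone, via difluoroboron chelate 5 (not isolated)
Conditions: AcOH, BF3·OEt2, 90 °C; then H2O/EtOH, 60 °C
Reagents that add atoms: acetic acid, CC(=O)O
Why: Friedel–Crafts acylation (through the O-acetate and a Fries shift) can only take the single unsubstituted ring carbon, which is ortho to the hydroxyl, and the difluoroboron chelate of the ortho-hydroxy ketone shields the product until it is hydrolysed.

Step 3
Reactants: 6 2-hydroxy-3,4,5,6-tetramethoxyacetophenone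
Product: 8 5,6,7,8-tetramethoxy-2-methyl-4H-chromen-4-one, via 1,3-diketone 7 (not isolated)
Conditions: NaH, EtOAc, THF, reflux; aq. HCl work-up; then cat. H2SO4, AcOH, 80 °C
Reagents that add atoms: ethyl acetate, CCOC(C)=O
Why: Crossed Claisen condensation of the methyl ketone enolate with ethyl acetate gives the β-diketone, and acid-catalysed cyclodehydration (phenol onto the distal carbonyl, loss of water) should close ring C.

Step 4
Reactants: 8 5,6,7,8-tetramethoxy-2-methyl-4H-chromen-4-one
Product: 9 5,6,7,8-tetramethoxy-4-oxo-4H-chromene-2-carbaldehyde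
Conditions: SeO2, 1,4-dioxane, reflux
Reagents that add atoms: selenium dioxide, O=[Se]=O
Why: Riley oxidation: the 2-methyl group is vinylogously activated by the C4 carbonyl, and the fully substituted ring A offers no competing C–H bond.

Step 5
Reactants: 9 5,6,7,8-tetramethoxy-4-oxo-4H-chromene-2-carbaldehyde
Product: 10 2-ethynyl-5,6,7,8-tetramethoxy-4H-chromen-4-one
Conditions: dimethyl (1-diazo-2-oxopropyl)phosphonate, K2CO3, MeOH/THF, 0 °C to rt
Reagents that add atoms: dimethyl (1-diazo-2-oxopropyl)phosphonate, CC(=O)C(=[N+]=[N-])P(=O)(OC)OC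
Why: Seyferth–Gilbert homologation in the Ohira–Bestmann form: the diazomethylphosphonate anion freed by methanolysis adds to the aldehyde, dimethyl phosphate is eliminated, and loss of N2 with 1,2-hydrogen shift gives the terminal alkyne at a temperature the electron-rich chromone should tolerate.

Step 6
Reactants: 11 methyl vinyl ether; 12 chromium hexacarbonyl, Cr(CO)6
Product: 15 pentacarbonyl[methoxy(1-methoxyvinyl)carbene]chromium, via 1-methoxyvinyllithium 13 (not isolated), via lithium acylchromate 14 (not isolated)
Conditions: t-BuLi, THF, −78 to 0 °C; Cr(CO)6, THF, 0 °C to rt; then Me3OBF4, CH2Cl2, 0 °C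
Reagents that add atoms: trimethyloxonium tetrafluoroborate, C[O+](C)C.F[B-](F)(F)F
Why: Fischer carbene synthesis: α-lithiation of the enol ether, addition of the vinyllithium to a carbonyl ligand, and O-methylation of the acylchromate by the hard oxonium salt.

Step 7
Reactants: 10 2-ethynyl-5,6,7,8-tetramethoxy-4H-chromen-4-one; 15 pentacarbonyl[methoxy(1-methoxyvinyl)carbene]chromium
Product: 17 2-(2-hydroxy-4,5-dimethoxyphenyl)-5,6,7,8-tetramethoxy-4H-chromen-4-one, via tricarbonylchromium arene complex 16 (not isolated)
Conditions: 15 (1.5 equiv), THF, 50 °C, Ar, slow addition of 10; then air, MeCN, rt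
Reagents that add atoms: none
Why: Thermal loss of one carbonyl ligand from 15 frees a site on zerovalent chromium, the terminal alkyne of 10 binds and inserts into the Cr=C bond (C5'–C6'), a carbonyl ligand then inserts to give a chromium-bound dienylketene (C1'–C2'), and this closes and tautomerises to the phenol complex 16, from which air removes the metal. The closest known reaction type is the Dötz benzannulation of alkenyl(alkoxy)carbene chromium complexes with terminal aryl, alkenyl and acyl alkynes, including α-oxygenated alkenyl carbenes such as dihydropyranyl ones. Ring B is closed by a six-electron electrocyclisation of the dienylketene that joins the ketene carbon C2' to the methylene terminus C3'. No stereocentre is formed. The step needs regioselective insertion, with the substituted alkyne carbon ending next to the carbonyl-derived C2', which the size difference between the chromon-2-yl group and hydrogen secures; it also needs reaction at the alkyne and not at the pyranone double bond, which the much higher affinity of the unsaturated chromium centre for a terminal alkyne over a trisubstituted oxygen-bearing alkene should provide. Slow addition of 10 to excess 15 should hold back double alkyne incorporation, and demetallation by air in place of a strong oxidant should stop the electron-rich 4-methoxyphenol short of the quinone.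

Step 8
Reactants: 17 2-(2-hydroxy-4,5-dimethoxyphenyl)-5,6,7,8-tetramethoxy-4H-chromen-4-one
Product: 18 5,6,7,8-tetramethoxy-2-(2,4,5-trimethoxyphenyl)-4H-chromen-4-one
Conditions: MeI, K2CO3, acetone, reflux
Reagents that add atoms: iodomethane, CI
Why: Williamson ether synthesis on the only free phenol, which is not chelated and is readily deprotonated by K2CO3.

Step 9
Reactants: 18 5,6,7,8-tetramethoxy-2-(2,4,5-trimethoxyphenyl)-4H-chromen-4-one
Product: 20 agehoustin E (5-hydroxy-6,7,8-trimethoxy-2-(2,4,5-trimethoxyphenyl)-4H-chromen-4-one), via dichloroboron chelate 19 (not isolated)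
Conditions: BCl3, CH2Cl2, −78 to 0 °C; then H2O, rt
Reagents that add atoms: none
Why: Chelation-directed Lewis-acid ether cleavage: BCl3 is held between the C4 carbonyl and the peri C5 methoxy oxygen in a six-membered chelate, so chloride should remove only that methyl group, while the other six aryl methyl ethers lack this assistance at low temperature.

**Compound list**

1 | 1,2,3,4-tetramethoxybenzene | COc1ccc(OC)c(OC)c1OC | starting material
2 | 2,3,4,5-tetramethoxyphenyllithium | [Li]c1cc(OC)c(OC)c(OC)c1OC | intermediate
3 | lithium trimethoxy(2,3,4,5-tetramethoxyphenyl)borate | [Li+].CO[B-](OC)(OC)c1cc(OC)c(OC)c(OC)c1OC | intermediate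
4 | 2,3,4,5-tetramethoxyphenol | Oc1cc(OC)c(OC)c(OC)c1OC | intermediate
5 | difluoroboron chelate of 2-hydroxy-3,4,5,6-tetramethoxyacetophenone | CC1=[O+][B-](F)(F)Oc2c(OC)c(OC)c(OC)c(OC)c12 | intermediate
6 | 2-hydroxy-3,4,5,6-tetramethoxyacetophenone | CC(=O)c1c(O)c(OC)c(OC)c(OC)c1OC | intermediate
7 | 1-(2-hydroxy-3,4,5,6-tetramethoxyphenyl)butane-1,3-dione | CC(=O)CC(=O)c1c(O)c(OC)c(OC)c(OC)c1OC | intermediate
8 | 5,6,7,8-tetramethoxy-2-methyl-4H-chromen-4-one | Cc1cc(=O)c2c(OC)c(OC)c(OC)c(OC)c2o1 | intermediate
9 | 5,6,7,8-tetramethoxy-4-oxo-4H-chromene-2-carbaldehyde | O=Cc1cc(=O)c2c(OC)c(OC)c(OC)c(OC)c2o1 | intermediate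
10 | 2-ethynyl-5,6,7,8-tetramethoxy-4H-chromen-4-one | C#Cc1cc(=O)c2c(OC)c(OC)c(OC)c(OC)c2o1 | intermediate
11 | methyl vinyl ether | C=COC | starting material
12 | chromium hexacarbonyl, Cr(CO)6 | [Cr].[C-]#[O+].[C-]#[O+].[C-]#[O+].[C-]#[O+].[C-]#[O+].[C-]#[O+] | starting material
13 | 1-methoxyvinyllithium | [Li]C(=C)OC | intermediate
14 | lithium pentacarbonyl(2-methoxy-1-oxidoprop-2-en-1-ylidene)chromate | [Li+].[O-]C(C(OC)=C)=[Cr].[C-]#[O+].[C-]#[O+].[C-]#[O+].[C-]#[O+].[C-]#[O+] | intermediate
15 | pentacarbonyl[methoxy(1-methoxyvinyl)carbene]chromium | COC(=C)C(OC)=[Cr].[C-]#[O+].[C-]#[O+].[C-]#[O+].[C-]#[O+].[C-]#[O+] | intermediate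
16 | tricarbonyl[η6-(ring B of 17)]chromium | COc1cc(O)c(-c2cc(=O)c3c(OC)c(OC)c(OC)c(OC)c3o2)cc1OC.[Cr].[C-]#[O+].[C-]#[O+].[C-]#[O+] | intermediate
17 | 2-(2-hydroxy-4,5-dimethoxyphenyl)-5,6,7,8-tetramethoxy-4H-chromen-4-one | COc1cc(O)c(-c2cc(=O)c3c(OC)c(OC)c(OC)c(OC)c3o2)cc1OC | intermediate
18 | 5,6,7,8-tetramethoxy-2-(2,4,5-trimethoxyphenyl)-4H-chromen-4-one | COc1cc(OC)c(-c2cc(=O)c3c(OC)c(OC)c(OC)c(OC)c3o2)cc1OC | intermediate
19 | 5-O-dichloroboryl chelate of 5-hydroxy-6,7,8-trimethoxy-2-(2,4,5-trimethoxyphenyl)-4H-chromen-4-one | COc1cc(OC)c(-c2cc(=O)c3c(OB(Cl)Cl)c(OC)c(OC)c(OC)c3o2)cc1OC | intermediate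
20 | agehoustin E, 5-hydroxy-6,7,8-trimethoxy-2-(2,4,5-trimethoxyphenyl)-4H-chromen-4-one | COc1cc(OC)c(-c2cc(=O)c3c(O)c(OC)c(OC)c(OC)c3o2)cc1OC | target

**Step count**

Total: 9 steps. Longest linear sequence: 8 steps (steps 1–5 and 7–9 from 1); step 6 is a one-step branch.

**Steps most likely to fail**

Step 7. The electron-poor conjugated alkyne may oligomerise, carbonyl insertion may stall (diversion to cyclobutenone or furan products), or the α-alkoxyvinyl carbene complex may decompose before it inserts. In that case ring B would be brought in ready-made. Setting out from 6, O-acylation with 2,4,5-trimethoxybenzoyl chloride in pyridine would give 2-acetyl-3,4,5,6-tetramethoxyphenyl 2,4,5-trimethoxybenzoate F1. Baker–Venkataraman acyl shift (KOH, pyridine, 50 °C) would give 1-(2-hydroxy-3,4,5,6-tetramethoxyphenyl)-3-(2,4,5-trimethoxyphenyl)propane-1,3-dione F2. Cyclodehydration (cat. H2SO4, AcOH, 80 °C) would come back to the route at 18, from which step 9 follows.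

Step 5. Under basic methanol, methoxide may add in conjugate fashion to the newly formed ethynyl group (a vinylogous ynone), or the pyranone may open at C2. The alkyne would then be introduced by acylation before ring C is closed. Setting out from 6, the dianion (LiHMDS, THF, −78 °C) would be C-acylated with 3-(triisopropylsilyl)propioloyl chloride to give 1-(2-hydroxy-3,4,5,6-tetramethoxyphenyl)-5-(triisopropylsilyl)pent-4-yne-1,3-dione F3, the bulky silyl group keeping nucleophiles off the alkyne terminus. Acid cyclodehydration (TsOH, toluene, 80 °C) would give 5,6,7,8-tetramethoxy-2-[(triisopropylsilyl)ethynyl]-4H-chromen-4-one F4. Buffered fluoride (TBAF, AcOH, THF, 0 °C) would remove silicon and come back to the route at 10.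

Step 4. Over-oxidation to the carboxylic acid, incomplete conversion, and carry-over of colloidal selenium may erode the aldehyde. The formyl carbon would then be installed at the ester level and adjusted by reduction and reoxidation. Setting out from 6, Claisen condensation with diethyl oxalate (NaOEt, EtOH) and acid cyclisation (HCl, EtOH, reflux) would give ethyl 5,6,7,8-tetramethoxy-4-oxo-4H-chromene-2-carboxylate F5. NaBH4 (MeOH, 0 °C) would reduce the activated ester to 2-(hydroxymethyl)-5,6,7,8-tetramethoxy-4H-chromen-4-one F6. MnO2 (CH2Cl2, rt) would come back to the route at 9.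

**Further compounds**

F1 | step 7 | 2-acetyl-3,4,5,6-tetramethoxyphenyl 2,4,5-trimethoxybenzoate | CC(=O)c1c(OC(=O)c2cc(OC)c(OC)cc2OC)c(OC)c(OC)c(OC)c1OC
F2 | step 7 | 1-(2-hydroxy-3,4,5,6-tetramethoxyphenyl)-3-(2,4,5-trimethoxyphenyl)propane-1,3-dione | COc1cc(OC)c(C(=O)CC(=O)c2c(O)c(OC)c(OC)c(OC)c2OC)cc1OC
F3 | step 5 | 1-(2-hydroxy-3,4,5,6-tetramethoxyphenyl)-5-(triisopropylsilyl)pent-4-yne-1,3-dione | COc1c(OC)c(OC)c(O)c(C(=O)CC(=O)C#C[Si](C(C)C)(C(C)C)C(C)C)c1OC
F4 | step 5 | 5,6,7,8-tetramethoxy-2-[(triisopropylsilyl)ethynyl]-4H-chromen-4-one | CC(C)[Si](C#Cc1cc(=O)c2c(OC)c(OC)c(OC)c(OC)c2o1)(C(C)C)C(C)C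
F5 | step 4 | ethyl 5,6,7,8-tetramethoxy-4-oxo-4H-chromene-2-carboxylate | CCOC(=O)c1cc(=O)c2c(OC)c(OC)c(OC)c(OC)c2o1
F6 | step 4 | 2-(hydroxymethyl)-5,6,7,8-tetramethoxy-4H-chromen-4-one | OCc1cc(=O)c2c(OC)c(OC)c(OC)c(OC)c2o1
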